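**Plan**

1. Retrosynthesis: take off the two benzyl ethers (O7, O5'), the O5 triflate and the 3-methoxy group, then cut O1–C8a, C4–C4a and O1–C2 together. Ring A becomes an aryne; C2, C3, C4 and ring B become an arylpropiolic acid.
2. Enabling feature: C4a and C8a are adjacent carbons of ring A, one carrying the acyl carbon C4 and the other O1, and they lie between O5 and the 8-methoxy group. This is the pattern an aryne leaves after inserting into the C–O bond of a carboxylic acid, and an O5 triflate makes the two aryne termini unequal.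
3. Forward: syringol gives a mirror-symmetric 2-silylresorcinol bis-triflate (steps 1–6); 2,4-dimethoxybenzaldehyde gives the arylpropiolic acid (steps 7–11). Step 12 joins them and closes ring C on ring A. C3 is then hydroxylated and methylated, the triflate is removed from O5, and both benzyl groups are cleaved.
4. Stereochemistry: the target has no stereocentre, so none has to be set.

Key step: step 12

Remark: flavone numbering (O1, C2–C4, C4a, C5–C8, C8a, primes for ring B) is used for all chromenones. Reactive species formed in the flask (aryne, organolithiums) are numbered as discrete compounds.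

**Route**

Step 1
Reactants: 1 2,6-dimethoxyphenol (syringol)
Product: 2 2-(benzyloxy)-1,3-dimethoxybenzene
Conditions: BnBr, K2CO3, DMF, 60 °C
Reagents that add atoms: benzyl bromide, BrCc1ccccc1
Why: Williamson ether synthesis on an acidic phenol; the benzyl group masks the future O7 and, being twisted out of plane between two methoxy groups, leaves those methoxy groups to direct the next substitution.

Step 2
Reactants: 2 2-(benzyloxy)-1,3-dimethoxybenzene
Product: 3 3-(benzyloxy)-1,5-dibromo-2,4-dimethoxybenzene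
Conditions: NBS (2.05 equiv), MeCN, 0 °C to rt, dark
Reagents that add atoms: N-bromosuccinimide, O=C1CCC(=O)N1Br
Why: Electrophilic aromatic bromination in which each bromine should enter ortho to one methoxy group and para to the other, as with pyrogallol trimethyl ether, so the position para to the benzyloxy group stays free.

Step 3
Reactants: 3 3-(benzyloxy)-1,5-dibromo-2,4-dimethoxybenzene
Product: 5 5-(benzyloxy)-4,6-dimethoxybenzene-1,3-diol, via bis(pinacol boronate) 4 (not isolated)
Conditions: B2pin2 (2.6 equiv), PdCl2(dppf) (5 mol %), KOAc, 1,4-dioxane, 90 °C; then 30% H2O2, aq. NaOH, THF, 0 °C; work-up with aq. Na2S2O3 and NH4Cl under argon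
Reagents that add atoms: hydrogen peroxide, OO; bis(pinacolato)diboron, CC1(C)OB(OC1(C)C)B1OC(C)(C)C(C)(C)O1 (its atoms remain only in 4)
Why: Twofold Miyaura borylation of the aryl bromides followed by alkaline peroxide oxidation of both C–B bonds is a standard way to replace bromine by hydroxyl on ortho-alkoxy arenes without organolithium reagents.

Step 4
Reactants: 5 5-(benzyloxy)-4,6-dimethoxybenzene-1,3-diol
Product: 6 5-(benzyloxy)-2-bromo-4,6-dimethoxybenzene-1,3-diol
Conditions: NBS (1.0 equiv), CH2Cl2, −78 to 0 °C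
Reagents that add atoms: N-bromosuccinimide, O=C1CCC(=O)N1Br
Why: Electrophilic bromination at the only ring C–H, which lies ortho to both hydroxy groups, so no regiochemical choice exists; low temperature and one equivalent should limit oxidation of the electron-rich ring.

Step 5
Reactants: 6 5-(benzyloxy)-2-bromo-4,6-dimethoxybenzene-1,3-diol
Product: 9 5-(benzyloxy)-4,6-dimethoxy-2-(trimethylsilyl)benzene-1,3-diol, via bis(trimethylsilyl) ether 7 (not isolated), via lithium silylphenoxide 8 (not isolated)
Conditions: (Me3Si)2NH, THF, 70 °C, then evaporation; n-BuLi (1.1 equiv), THF, −78 °C to rt; sat. aq. NH4Cl, rt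
Reagents that add atoms: hexamethyldisilazane, C[Si](C)(C)N[Si](C)(C)C
Why: O-silylation, bromine–lithium exchange and 1,3-retro-Brook migration of one silyl group from oxygen to the aryl carbanion is the standard entry to ortho-silyl phenols, and the remaining aryl silyl ether is hydrolysed on work-up.

Step 6
Reactants: 9 5-(benzyloxy)-4,6-dimethoxy-2-(trimethylsilyl)benzene-1,3-diol
Product: 10 5-(benzyloxy)-4,6-dimethoxy-2-(trimethylsilyl)-1,3-phenylene bis(trifluoromethanesulfonate)
Conditions: Tf2O (2.4 equiv), pyridine, CH2Cl2, 0 °C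
Reagents that add atoms: trifluoromethanesulfonic anhydride, O=S(=O)(OS(=O)(=O)C(F)(F)F)C(F)(F)F
Why: O-sulfonylation of both phenols with triflic anhydride and pyridine, routine for ortho-silyl phenols, should give the mirror-symmetric aryne precursor.

Step 7
Reactants: 11 2,4-dimethoxybenzaldehyde
Product: 13 2,4-dimethoxyphenol, via aryl formate 12 (not isolated)
Conditions: mCPBA, CH2Cl2, rt; then NaOH, MeOH/H2O, rt; acidic work-up
Reagents that add atoms: 3-chloroperoxybenzoic acid, O=C(OO)c1cccc(Cl)c1
Why: Baeyer–Villiger oxidation of an electron-rich benzaldehyde (Dakin-type) proceeds with aryl migration to the formate, which is saponified in the same flask.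

Step 8
Reactants: 13 2,4-dimethoxyphenol
Product: 14 1-(benzyloxy)-2,4-dimethoxybenzene
Conditions: BnBr, K2CO3, DMF, 60 °C
Reagents that add atoms: benzyl bromide, BrCc1ccccc1
Why: Williamson ether synthesis; the benzyl ether will become the 5'-hydroxy group and is removed together with the O7 benzyl group at the end.

Step 9
Reactants: 14 1-(benzyloxy)-2,4-dimethoxybenzene
Product: 16 5-(benzyloxy)-2,4-dimethoxybenzaldehyde, via iminium chloride 15 (not isolated)
Conditions: POCl3, DMF, 0 to 70 °C; then aq. NaOAc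
Reagents that add atoms: N,N-dimethylformamide, CN(C)C=O; water, O
Why: Vilsmeier–Haack formylation should enter para to the 2-methoxy and ortho to the 4-methoxy group, the most activated unhindered site, as with 1,2,4-trimethoxybenzene.

Step 10
Reactants: 16 5-(benzyloxy)-2,4-dimethoxybenzaldehyde
Product: 17 1-(benzyloxy)-5-(2,2-dibromoethenyl)-2,4-dimethoxybenzene
Conditions: CBr4, PPh3, CH2Cl2, 0 °C
Reagents that add atoms: carbon tetrabromide, BrC(Br)(Br)Br
Why: First stage of the Corey–Fuchs reaction, a Wittig-type dibromo-olefination of an aromatic aldehyde.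

Step 11
Reactants: 17 1-(benzyloxy)-5-(2,2-dibromoethenyl)-2,4-dimethoxybenzene
Product: 19 3-[5-(benzyloxy)-2,4-dimethoxyphenyl]prop-2-ynoic acid, via lithium acetylide 18 (not isolated)
Conditions: n-BuLi (2.2 equiv), THF, −78 °C; CO2 (g), −78 °C to rt; aq. HCl
Reagents that add atoms: carbon dioxide, O=C=O
Why: Second stage of the Corey–Fuchs sequence, in which elimination and bromine–lithium exchange give the lithium acetylide, which is carboxylated by CO2.

Step 12
Reactants: 10 5-(benzyloxy)-4,6-dimethoxy-2-(trimethylsilyl)-1,3-phenylene bis(trifluoromethanesulfonate); 19 3-[5-(benzyloxy)-2,4-dimethoxyphenyl]prop-2-ynoic acid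
Product: 22 7-(benzyloxy)-2-[5-(benzyloxy)-2,4-dimethoxyphenyl]-6,8-dimethoxy-4-oxo-4H-chromen-5-yl trifluoromethanesulfonate, via triflyloxy aryne 20 (not isolated), via hydroxyaryl ynone 21 (not isolated)
Conditions: 10 (1.5 equiv), CsF (4 equiv), THF, 125 °C, sealed tube
Reagents that add atoms: none
Why: Fluoride attacks silicon and, because the two triflates are equivalent, only one aryne (20) can form; the caesium carboxylate of 19 then bonds through oxygen to the aryne carbon next to the methoxy group (future C8a), the carbanion left at future C4a attacks the aryl ester carbonyl through a four-membered transition state, and the strained adduct opens to the phenoxide of ynone 21, a net insertion into the acid C–O bond that forms O1–C8a and C4–C4a. The phenoxide then adds to the ynone β-carbon in a 6-endo-dig oxa-Michael closure that forms O1–C2 and ring C, and the acid proton ends on C3. The closest known chemistry is the fluoride-mediated, metal-free insertion of arynes into the C–O bond of carboxylic acids, which gives flavones from arylpropiolic acids, together with the established distal attack of nucleophiles on 3-(triflyloxy)arynes. No stereocentre is formed. The step needs oxygen to attack C8a and not C4a, which the triflyloxy group should secure because it is a much stronger σ-acceptor than methoxy, so it distorts the aryne toward attack at the far carbon and stabilises the charge developing beside it. It also needs the C4a carbanion to take the acyl group before it expels the neighbouring triflate, which the adjacent, very electrophilic ynoate carbonyl in proton-free THF should favour (as silyl transfer does in the known silylamination of 3-(triflyloxy)arynes), and it needs 6-endo over 5-exo closure, which the hot basic medium favours thermodynamically.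

Step 13
Reactants: 22 7-(benzyloxy)-2-[5-(benzyloxy)-2,4-dimethoxyphenyl]-6,8-dimethoxy-4-oxo-4H-chromen-5-yl trifluoromethanesulfonate
Product: 25 7-(benzyloxy)-2-[5-(benzyloxy)-2,4-dimethoxyphenyl]-3-hydroxy-6,8-dimethoxy-4-oxo-4H-chromen-5-yl trifluoromethanesulfonate, via 3-lithioflavone 23 (not isolated), via dimethyl boronate 24 (not isolated)
Conditions: LiN(iPr)2 (1.2 equiv), THF, −78 °C; B(OMe)3, −78 to 0 °C; AcOH, 30% H2O2, 0 °C to rt
Reagents that add atoms: hydrogen peroxide, OO; trimethyl borate, COB(OC)OC (its atoms remain only in 24)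
Why: C3 lithiation of a flavone at the vinylic C–H α to the carbonyl, borylation and oxidative C–B cleavage is the known lithiation route to flavonols, and ring A has no C–H ortho to the triflate, so an anionic thia-Fries rearrangement is excluded.

Step 14
Reactants: 25 7-(benzyloxy)-2-[5-(benzyloxy)-2,4-dimethoxyphenyl]-3-hydroxy-6,8-dimethoxy-4-oxo-4H-chromen-5-yl trifluoromethanesulfonate
Product: 26 7-(benzyloxy)-2-[5-(benzyloxy)-2,4-dimethoxyphenyl]-3,6,8-trimethoxy-4-oxo-4H-chromen-5-yl trifluoromethanesulfonate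
Conditions: MeI, K2CO3, acetone, 40 °C
Reagents that add atoms: iodomethane, CI
Why: Williamson O-methylation of the acidic 3-hydroxy group; O5 is masked as the triflate and cannot compete.

Step 15
Reactants: 26 7-(benzyloxy)-2-[5-(benzyloxy)-2,4-dimethoxyphenyl]-3,6,8-trimethoxy-4-oxo-4H-chromen-5-yl trifluoromethanesulfonate
Product: 27 7-(benzyloxy)-2-[5-(benzyloxy)-2,4-dimethoxyphenyl]-5-hydroxy-3,6,8-trimethoxy-4H-chromen-4-one
Conditions: aq. Et4NOH (2.5 equiv), 1,4-dioxane, rt; then 1 M HCl
Reagents that add atoms: none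
Why: Hydroxide attacks sulfur of the aryl triflate and releases the phenoxide (S–O cleavage with Et4NOH in dioxane is a mild, known triflate deprotection), and the freed 5-hydroxy group is stabilised by its hydrogen bond to the C4 carbonyl.

Step 16
Reactants: 27 7-(benzyloxy)-2-[5-(benzyloxy)-2,4-dimethoxyphenyl]-5-hydroxy-3,6,8-trimethoxy-4H-chromen-4-one
Product: 28 5,7-dihydroxy-2-(5-hydroxy-2,4-dimethoxyphenyl)-3,6,8-trimethoxy-4H-chromen-4-one
Conditions: H2 (1 atm), 10% Pd/C, EtOAc/MeOH, rt
Reagents that add atoms: none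
Why: Hydrogenolysis of the two benzyl aryl ethers over Pd/C; the tetrasubstituted C2=C3 bond of a 3-methoxyflavone and the aryl methyl ethers should be inert under these conditions.

**Compound list**

1 | 2,6-dimethoxyphenol (syringol) | COc1cccc(OC)c1O | starting material
2 | 2-(benzyloxy)-1,3-dimethoxybenzene | COc1cccc(OC)c1OCc1ccccc1 | intermediate
3 | 3-(benzyloxy)-1,5-dibromo-2,4-dimethoxybenzene | COc1c(Br)cc(Br)c(OC)c1OCc1ccccc1 | intermediate
4 | 2,2'-[5-(benzyloxy)-4,6-dimethoxy-1,3-phenylene]bis(4,4,5,5-tetramethyl-1,3,2-dioxaborolane) | COc1c(B2OC(C)(C)C(C)(C)O2)cc(B2OC(C)(C)C(C)(C)O2)c(OC)c1OCc1ccccc1 | intermediate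
5 | 5-(benzyloxy)-4,6-dimethoxybenzene-1,3-diol | COc1c(O)cc(O)c(OC)c1OCc1ccccc1 | intermediate
6 | 5-(benzyloxy)-2-bromo-4,6-dimethoxybenzene-1,3-diol | COc1c(O)c(Br)c(O)c(OC)c1OCc1ccccc1 | intermediate
7 | [5-(benzyloxy)-2-bromo-4,6-dimethoxy-1,3-phenylene]bis(oxy)bis(trimethylsilane) | COc1c(O[Si](C)(C)C)c(Br)c(O[Si](C)(C)C)c(OC)c1OCc1ccccc1 | intermediate
8 | lithium 5-(benzyloxy)-4,6-dimethoxy-2-(trimethylsilyl)-3-[(trimethylsilyl)oxy]phenolate | [Li+].COc1c([O-])c([Si](C)(C)C)c(O[Si](C)(C)C)c(OC)c1OCc1ccccc1 | intermediate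
9 | 5-(benzyloxy)-4,6-dimethoxy-2-(trimethylsilyl)benzene-1,3-diol | COc1c(O)c([Si](C)(C)C)c(O)c(OC)c1OCc1ccccc1 | intermediate
10 | 5-(benzyloxy)-4,6-dimethoxy-2-(trimethylsilyl)-1,3-phenylene bis(trifluoromethanesulfonate) | COc1c(OCc2ccccc2)c(OC)c(OS(=O)(=O)C(F)(F)F)c([Si](C)(C)C)c1OS(=O)(=O)C(F)(F)F | intermediate
11 | 2,4-dimethoxybenzaldehyde | COc1ccc(C=O)c(OC)c1 | starting material
12 | 2,4-dimethoxyphenyl formate | COc1ccc(OC=O)c(OC)c1 | intermediate
13 | 2,4-dimethoxyphenol | COc1ccc(O)c(OC)c1 | intermediate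
14 | 1-(benzyloxy)-2,4-dimethoxybenzene | COc1ccc(OCc2ccccc2)c(OC)c1 | intermediate
15 | N-{[5-(benzyloxy)-2,4-dimethoxyphenyl]methylidene}-N-methylmethanaminium chloride | COc1cc(OC)c(C=[N+](C)C)cc1OCc1ccccc1.[Cl-] | intermediate
16 | 5-(benzyloxy)-2,4-dimethoxybenzaldehyde | COc1cc(OC)c(C=O)cc1OCc1ccccc1 | intermediate
17 | 1-(benzyloxy)-5-(2,2-dibromoethenyl)-2,4-dimethoxybenzene | COc1cc(OC)c(C=C(Br)Br)cc1OCc1ccccc1 | intermediate
18 | {[5-(benzyloxy)-2,4-dimethoxyphenyl]ethynyl}lithium | [Li]C#Cc1cc(OCc2ccccc2)c(OC)cc1OC | intermediate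
19 | 3-[5-(benzyloxy)-2,4-dimethoxyphenyl]prop-2-ynoic acid | O=C(O)C#Cc1cc(OCc2ccccc2)c(OC)cc1OC | intermediate
20 | 5-(benzyloxy)-4,6-dimethoxy-3-[(trifluoromethanesulfonyl)oxy]benzyne (1,2-didehydrobenzene) | COC1=C(OCc2ccccc2)C(OC)=C(OS(=O)(=O)C(F)(F)F)C#C1 | intermediate
21 | 3-(benzyloxy)-6-{3-[5-(benzyloxy)-2,4-dimethoxyphenyl]prop-2-ynoyl}-5-hydroxy-2,4-dimethoxyphenyl trifluoromethanesulfonate | COc1cc(OC)c(C#CC(=O)c2c(O)c(OC)c(OCc3ccccc3)c(OC)c2OS(=O)(=O)C(F)(F)F)cc1OCc1ccccc1 | intermediate
22 | 7-(benzyloxy)-2-[5-(benzyloxy)-2,4-dimethoxyphenyl]-6,8-dimethoxy-4-oxo-4H-chromen-5-yl trifluoromethanesulfonate | COc1cc(OC)c(-c2cc(=O)c3c(OS(=O)(=O)C(F)(F)F)c(OC)c(OCc4ccccc4)c(OC)c3o2)cc1OCc1ccccc1 | intermediate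
23 | 3-lithio derivative of 22 (lithium on C3) | COc1cc(OC)c(-c2oc3c(OC)c(OCc4ccccc4)c(OC)c(OS(=O)(=O)C(F)(F)F)c3c(=O)c2[Li])cc1OCc1ccccc1 | intermediate
24 | dimethyl {7-(benzyloxy)-2-[5-(benzyloxy)-2,4-dimethoxyphenyl]-6,8-dimethoxy-4-oxo-5-[(trifluoromethanesulfonyl)oxy]-4H-chromen-3-yl}boronate | COc1cc(OC)c(-c2oc3c(OC)c(OCc4ccccc4)c(OC)c(OS(=O)(=O)C(F)(F)F)c3c(=O)c2B(OC)OC)cc1OCc1ccccc1 | intermediate
25 | 7-(benzyloxy)-2-[5-(benzyloxy)-2,4-dimethoxyphenyl]-3-hydroxy-6,8-dimethoxy-4-oxo-4H-chromen-5-yl trifluoromethanesulfonate | COc1cc(OC)c(-c2oc3c(OC)c(OCc4ccccc4)c(OC)c(OS(=O)(=O)C(F)(F)F)c3c(=O)c2O)cc1OCc1ccccc1 | intermediate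
26 | 7-(benzyloxy)-2-[5-(benzyloxy)-2,4-dimethoxyphenyl]-3,6,8-trimethoxy-4-oxo-4H-chromen-5-yl trifluoromethanesulfonate | COc1cc(OC)c(-c2oc3c(OC)c(OCc4ccccc4)c(OC)c(OS(=O)(=O)C(F)(F)F)c3c(=O)c2OC)cc1OCc1ccccc1 | intermediate
27 | 7-(benzyloxy)-2-[5-(benzyloxy)-2,4-dimethoxyphenyl]-5-hydroxy-3,6,8-trimethoxy-4H-chromen-4-one | COc1cc(OC)c(-c2oc3c(OC)c(OCc4ccccc4)c(OC)c(O)c3c(=O)c2OC)cc1OCc1ccccc1 | intermediate
28 | 5,7-dihydroxy-2-(5-hydroxy-2,4-dimethoxyphenyl)-3,6,8-trimethoxy-4H-chromen-4-one | COc1cc(OC)c(-c2oc3c(OC)c(O)c(OC)c(O)c3c(=O)c2OC)cc1O | target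

**Totals**

Total step count: 16.
Longest linear sequence: 11 steps (steps 1–6 and 12–16, from syringol).

**Steps most likely to fail**

1. Step 12. Several things may go wrong:
 - the C4a carbanion may expel the neighbouring triflate (a second aryne) before the acyl shift;
 - the carboxylate may attack the wrong aryne terminus;
 - the propiolic acid may decarboxylate at 125 °C;
 - the phenoxide may close 5-exo to an aurone.

 Fallback: a classical chalcone route that sets out from diol 5 (with aldehyde 16) and comes back at 22. Friedel–Crafts C-acetylation of 5 at its only ring C–H (Ac2O, BF3·OEt2, 0 °C to rt) would give 1-[4-(benzyloxy)-2,6-dihydroxy-3,5-dimethoxyphenyl]ethan-1-one F1. Claisen–Schmidt condensation with 16 (KOH, EtOH) would give (E)-1-[4-(benzyloxy)-2,6-dihydroxy-3,5-dimethoxyphenyl]-3-[5-(benzyloxy)-2,4-dimethoxyphenyl]prop-2-en-1-one F2. Iodine-catalysed oxidative cyclisation in DMSO at 120 °C would close ring C to 7-(benzyloxy)-2-[5-(benzyloxy)-2,4-dimethoxyphenyl]-5-hydroxy-6,8-dimethoxy-4H-chromen-4-one F3; the two hydroxy groups are equivalent, so only one flavone can form. Triflation (Tf2O, pyridine) then returns to 22.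

2. Step 13. The lithiation may be incomplete or unselective: the amide base may attack the triflate sulfur, the 3-lithio species may ring-open to the ynone phenoxide, or metalation may occur between the two methoxy groups of ring B.

 Fallback: an oxidation route that sets out from 22 and comes back at 25. Epoxidation of C2=C3 with dimethyldioxirane (acetone/CH2Cl2, 0 °C to rt) would give the racemic, cis-fused 2,3-epoxide of 22 F4. Catalytic p-TsOH in CH2Cl2 would open the epoxide at C2 and tautomerise it to flavonol 25.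

3. Step 4. The very electron-rich diol may be oxidised in competition with ring bromination, and material may be lost in handling this air-sensitive compound.

 Fallback: silicon is introduced by deprotonation, setting out from dibromide 3 and coming back at 9, so that steps 3–5 are bypassed. LiN(iPr)2 with Me3SiCl present in THF at −78 °C would remove the proton between the two bromines and give [4-(benzyloxy)-2,6-dibromo-3,5-dimethoxyphenyl]trimethylsilane F5. Twofold bromine–lithium exchange (t-BuLi, THF, −78 °C) and quenching with B(OMe)3 would give tetramethyl [5-(benzyloxy)-4,6-dimethoxy-2-(trimethylsilyl)-1,3-phenylene]bis(boronate) F6. Alkaline H2O2 would oxidise F6 to 9.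

**Further compounds**

F1 | step 12 | 1-[4-(benzyloxy)-2,6-dihydroxy-3,5-dimethoxyphenyl]ethan-1-one | CC(=O)c1c(O)c(OC)c(OCc2ccccc2)c(OC)c1O
F2 | step 12 | (E)-1-[4-(benzyloxy)-2,6-dihydroxy-3,5-dimethoxyphenyl]-3-[5-(benzyloxy)-2,4-dimethoxyphenyl]prop-2-en-1-one | COc1cc(OC)c(/C=C/C(=O)c2c(O)c(OC)c(OCc3ccccc3)c(OC)c2O)cc1OCc1ccccc1
F3 | step 12 | 7-(benzyloxy)-2-[5-(benzyloxy)-2,4-dimethoxyphenyl]-5-hydroxy-6,8-dimethoxy-4H-chromen-4-one | COc1cc(OC)c(-c2cc(=O)c3c(O)c(OC)c(OCc4ccccc4)c(OC)c3o2)cc1OCc1ccccc1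
F4 | step 13 | racemic cis-fused 2,3-epoxide of 22 (a 1a,7a-dihydro-7H-oxireno[2,3-b]chromen-7-one; one enantiomer drawn) | COc1cc(OC)c([C@@]23O[C@@H]2C(=O)c2c(OS(=O)(=O)C(F)(F)F)c(OC)c(OCc4ccccc4)c(OC)c2O3)cc1OCc1ccccc1
F5 | step 4 | [4-(benzyloxy)-2,6-dibromo-3,5-dimethoxyphenyl]trimethylsilane | COc1c(Br)c([Si](C)(C)C)c(Br)c(OC)c1OCc1ccccc1
F6 | step 4 | tetramethyl [5-(benzyloxy)-4,6-dimethoxy-2-(trimethylsilyl)-1,3-phenylene]bis(boronate) | COc1c(B(OC)OC)c([Si](C)(C)C)c(B(OC)OC)c(OC)c1OCc1ccccc1
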